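The target is a bisabolane, and its ring is closed at the C1–C2 bond by an intramolecular carbonyl-ene reaction of a linear C15 aldehyde, (6Z)-4,9-diacetoxy-2,3-dihydrofarnesal. The step exploits the homoallylic-alcohol relationship O–C2–C1–C7(–C14) between the oxygenated ring carbon C2, the neighbouring ring carbon C1 and the side-chain branch point C7. In one operation it forms the cyclohexane, sets C1 and C2 trans under control of the C4-methyl/C5-acetoxy pair, and unveils a C7=C14 methylene next to the new C2 hydroxyl, which then directs hydrogenation to set C7. The precursor is built from prenal, an allenylboronate, oxirane, MeMgBr and a crotyl donor; angeloylation ends the route.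

Key step: step 9

Numbering: atom labels C1–C15 in the text are bisabolane numbers of the target (cyclohexane C1–C6: C1 bears the side chain, C2 the angelate, C4 the methyl C15, C5 an acetate; side chain C7 with methyl C14, C8, C9 with the second acetate, C10=C11 with methyls C12 and C13). Locants inside systematic names belong to the compound named.

Assumption: (R)-TRIP is taken to direct Re-face addition and the (S)-SEGPHOS iridium catalyst Si-face addition to the carbonyl, as in the parent allylations; should either sense prove opposite, the antipodal catalyst is used.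

Step 1
Reactants: 1 3-methylbut-2-enal (prenal); 2 allenylboronic acid pinacol ester
Product: 4 (4R)-6-methylhept-5-en-1-yn-4-ol, via pinacol borate ester 3 (not isolated)
Conditions: (R)-TRIP [(R)-3,3'-bis(2,4,6-triisopropylphenyl)-1,1'-binaphthyl-2,2'-diyl hydrogen phosphate] (10 mol %), 4 Å MS, toluene, −20 °C; aq. NaHCO3
Reagents that add atoms: none
Why: Chiral-phosphoric-acid-catalysed propargylboration of an aldehyde: the allenylboronate adds in the SE2' sense through a closed six-membered transition state (giving the homopropargylic, not the allenic, alcohol), and the catalyst, hydrogen-bonded to the boronate oxygen and the formyl hydrogen, should expose the Re face of the enal so that C9 is formed as R.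

Step 2
Reactants: 4 (4R)-6-methylhept-5-en-1-yn-4-ol
Product: 5 tert-butyldimethyl{[(4R)-6-methylhept-5-en-1-yn-4-yl]oxy}silane
Conditions: TBSCl, imidazole, DMF, 0 °C → rt
Reagents that add atoms: tert-butyldimethylsilyl chloride, CC(C)(C)[Si](C)(C)Cl
Why: Silylation (silyl ether formation) masks O9 against the organolithium and Grignard reagents and prevents it from acting as a second directing group in step 4; no stereocentre is affected.

Step 3
Reactants: 5 tert-butyldimethyl{[(4R)-6-methylhept-5-en-1-yn-4-yl]oxy}silane; 6 oxirane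
Product: 8 (6R)-6-(tert-butyldimethylsilyloxy)-8-methylnon-7-en-3-yn-1-ol, via lithium acetylide 7 (not isolated)
Conditions: n-BuLi, THF, −78 °C; BF3·OEt2, then 6, −78 °C; aq. NH4Cl
Reagents that add atoms: none
Why: Alkynylation of an epoxide: the lithium acetylide opens BF3-activated oxirane to add C6 and C5 and to leave the primary homopropargylic hydroxyl needed as directing group in step 4; no stereocentre is formed.

Step 4
Reactants: 8 (6R)-6-(tert-butyldimethylsilyloxy)-8-methylnon-7-en-3-yn-1-ol
Product: 10 (3Z,6R)-6-(tert-butyldimethylsilyloxy)-4,8-dimethylnona-3,7-dien-1-ol, via alkenylmagnesium alkoxide 9 (not isolated)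
Conditions: MeMgBr (5 equiv), Fe(acac)3 (20 mol %), THF, −20 → 0 °C; aq. NH4Cl
Reagents that add atoms: methylmagnesium bromide, C[Mg]Br
Why: Iron-catalysed, alkoxide-directed syn-carbomagnesiation of a homopropargylic alcohol: methyl (C14) is delivered to the distal alkyne carbon C7 and magnesium to the proximal C1 within the alkoxide chelate, so that protonation leaves H-1 cis to C14 and thus the Z alkene (C6 cis to C8) that step 9 requires.

Step 5
Reactants: 10 (3Z,6R)-6-(tert-butyldimethylsilyloxy)-4,8-dimethylnona-3,7-dien-1-ol; 11 but-3-en-2-yl acetate (racemic)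
Product: 13 (3S,4R,6Z,9R)-9-(tert-butyldimethylsilyloxy)-3,7,11-trimethyldodeca-1,6,10-trien-4-ol, via transient aldehyde 12 (not isolated)
Conditions: [Ir(cod)Cl]2 (2.5 mol %), (S)-SEGPHOS (5 mol %), 4-cyano-3-nitrobenzoic acid (10 mol %), Cs2CO3 (20 mol %), THF, 90 °C
Reagents that add atoms: none
Why: Iridium-catalysed transfer-hydrogenative carbonyl crotylation from the alcohol oxidation level: the catalyst dehydrogenates the primary alcohol to aldehyde 12, which is trapped at once by the (E)-σ-crotyliridium species through a closed chair transition state (anti C4-methyl/C5-hydroxyl), the (S)-ligand being expected to direct addition to the Si face and so to set 5R and 4S.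

Step 6
Reactants: 13 (3S,4R,6Z,9R)-9-(tert-butyldimethylsilyloxy)-3,7,11-trimethyldodeca-1,6,10-trien-4-ol
Product: 15 (3S,4R,6Z,9R)-3,7,11-trimethyldodeca-1,6,10-triene-4,9-diyl diacetate, via diol 14 (not isolated)
Conditions: TBAF, THF, rt; then Ac2O, Et3N, DMAP, 0 °C → rt (one flask)
Reagents that add atoms: acetic anhydride, CC(=O)OC(C)=O
Why: Fluoride desilylation followed in the same flask by DMAP-catalysed acetylation (esterification) places the two acetates of the target on O5 and O9 before the C2 hydroxyl exists, without touching a stereocentre.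

Step 7
Reactants: 15 (3S,4R,6Z,9R)-3,7,11-trimethyldodeca-1,6,10-triene-4,9-diyl diacetate
Product: 17 (3S,4R,6Z,9R)-1-hydroxy-3,7,11-trimethyldodeca-6,10-diene-4,9-diyl diacetate, via B-alkyl-9-BBN adduct 16 (not isolated)
Conditions: 9-BBN, THF, 0 °C → rt; then 30% H2O2, aq. NaOAc, 0 °C
Reagents that add atoms: hydrogen peroxide, OO
Why: Hydroboration–oxidation: 9-BBN adds anti-Markovnikov to the monosubstituted C2=C3 alkene far faster than to the two trisubstituted alkenes, and the acetate-buffered peroxide oxidation gives the primary alcohol without cleaving the esters.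

Step 8
Reactants: 17 (3S,4R,6Z,9R)-1-hydroxy-3,7,11-trimethyldodeca-6,10-diene-4,9-diyl diacetate
Product: 18 (3S,4R,6Z,9R)-3,7,11-trimethyl-1-oxododeca-6,10-diene-4,9-diyl diacetate
Conditions: Dess–Martin periodinane, NaHCO3, CH2Cl2, 0 °C → rt
Reagents that add atoms: none
Why: Dess–Martin oxidation of the primary alcohol under buffered conditions gives the aldehyde (C2) without epimerisation, acyl migration or attack on the alkenes.

Step 9
Reactants: 18 (3S,4R,6Z,9R)-3,7,11-trimethyl-1-oxododeca-6,10-diene-4,9-diyl diacetate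
Product: 19 (1S,2R,4S,5R,9R)-5,9-diacetoxybisabola-7(14),10-dien-2-ol
Conditions: Al(OC6H3Ph2-2,6)3 (aluminium tris(2,6-diphenylphenoxide), 10 mol %), toluene, −20 → 0 °C
Reagents that add atoms: none
Why: Intramolecular carbonyl-ene reaction: the aldehyde, bound in the pocket of the bulky aluminium phenoxide, is attacked at C2 by alkene carbon C1 while its oxygen takes a hydrogen from C14 in a concerted six-centre process, which forms the C1–C2 bond, the C2 hydroxyl and the C7=C14 methylene. The closest known reaction is the Lewis-acid-catalysed cyclisation of citronellal to isopulegol, of which 18 is a 4,9-dioxygenated homologue. The six-membered carbocycle closes in the 6-exo mode (C1 and C2 become ring atoms, C7 and the oxygen stay exocyclic) through a chair-like transition state. C1 (S) and C2 (R) should arise trans-diequatorial in the chair that keeps the C4 methyl equatorial and the smaller C5 acetoxy axial, so the C4/C5 pair set in step 5 controls both new centres. The step needs hydrogen transfer from C14 and not from C8, which the Z geometry secures because only the alkene substituent trans to C6 lies under the carbonyl oxygen in the chair, and it needs the trans isomer (not the axial-hydroxyl one), which the bulky catalyst favours. It also needs activation of the aldehyde without ionisation of the C9 allylic acetate, for which a hindered, aldehyde-selective Lewis acid at low temperature is chosen.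

Step 10
Reactants: 19 (1S,2R,4S,5R,9R)-5,9-diacetoxybisabola-7(14),10-dien-2-ol
Product: 20 (1S,2R,4S,5R,7R,9R)-5,9-diacetoxybisabol-10-en-2-ol
Conditions: [Rh(nbd)(dppb)]BF4 (5 mol %), H2 (50 atm), CH2Cl2, rt
Reagents that add atoms: none
Why: Hydroxyl-directed homogeneous hydrogenation: the cationic rhodium catalyst binds the C2 hydroxyl and the C7=C14 alkene in the rotamer that keeps C8 eclipsed with H-1 (least allylic 1,2-strain), so that hydrogen is delivered to C7 from the face turned toward the hydroxyl and C7 is set as R, while the unbound trisubstituted C10=C11 alkene should not react.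

Step 11
Reactants: 20 (1S,2R,4S,5R,7R,9R)-5,9-diacetoxybisabol-10-en-2-ol; 21 angelic acid
Product: 22 (1S,2R,4S,5R,7R,9R)-5,9-diacetoxy-2-(angeloyloxy)bisabol-10-ene (target)
Conditions: 21, 2,4,6-trichlorobenzoyl chloride, Et3N, toluene, rt; then 20, 80 °C
Reagents that add atoms: none
Why: Yamaguchi esterification: the mixed anhydride of angelic acid acylates the hindered equatorial C2 hydroxyl on heating without a nucleophilic catalyst, conditions chosen because they retain the Z geometry of the angelate instead of isomerising it to the tiglate.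

Compound list
1 | 3-methylbut-2-enal (prenal) | CC(C)=CC=O | starting material
2 | allenylboronic acid pinacol ester, 4,4,5,5-tetramethyl-2-(propa-1,2-dien-1-yl)-1,3,2-dioxaborolane | C=C=CB1OC(C)(C)C(C)(C)O1 | starting material
3 | pinacol borate ester of 4, 4,4,5,5-tetramethyl-2-{[(4R)-6-methylhept-5-en-1-yn-4-yl]oxy}-1,3,2-dioxaborolane | C#CC[C@H](C=C(C)C)OB1OC(C)(C)C(C)(C)O1 | intermediate (not isolated)
4 | (4R)-6-methylhept-5-en-1-yn-4-ol | C#CC[C@H](C=C(C)C)O | intermediate
5 | tert-butyldimethyl{[(4R)-6-methylhept-5-en-1-yn-4-yl]oxy}silane | C#CC[C@H](C=C(C)C)O[Si](C)(C)C(C)(C)C | intermediate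
6 | oxirane (ethylene oxide) | C1CO1 | starting material
7 | lithium acetylide of 5 | [Li]C#CC[C@H](C=C(C)C)O[Si](C)(C)C(C)(C)C | intermediate (not isolated)
8 | (6R)-6-(tert-butyldimethylsilyloxy)-8-methylnon-7-en-3-yn-1-ol | OCCC#CC[C@H](C=C(C)C)O[Si](C)(C)C(C)(C)C | intermediate
9 | alkenylmagnesium alkoxide: bromomagnesium alkoxide of 10 carrying MgBr in place of H on C1 (Mg cis to the C14 methyl) | Br[Mg]OCC/C([Mg]Br)=C(/C)C[C@H](C=C(C)C)O[Si](C)(C)C(C)(C)C | intermediate (not isolated)
10 | (3Z,6R)-6-(tert-butyldimethylsilyloxy)-4,8-dimethylnona-3,7-dien-1-ol | OCC/C=C(/C)C[C@H](C=C(C)C)O[Si](C)(C)C(C)(C)C | intermediate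
11 | but-3-en-2-yl acetate (racemic α-methylallyl acetate) | CC(OC(C)=O)C=C | starting material
12 | (3Z,6R)-6-(tert-butyldimethylsilyloxy)-4,8-dimethylnona-3,7-dienal | O=CC/C=C(/C)C[C@H](C=C(C)C)O[Si](C)(C)C(C)(C)C | intermediate (not isolated)
13 | (3S,4R,6Z,9R)-9-(tert-butyldimethylsilyloxy)-3,7,11-trimethyldodeca-1,6,10-trien-4-ol | C=C[C@H](C)[C@H](O)C/C=C(/C)C[C@H](C=C(C)C)O[Si](C)(C)C(C)(C)C | intermediate
14 | (3S,4R,6Z,9R)-3,7,11-trimethyldodeca-1,6,10-triene-4,9-diol | C=C[C@H](C)[C@H](O)C/C=C(/C)C[C@H](C=C(C)C)O | intermediate (not isolated)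
15 | (3S,4R,6Z,9R)-3,7,11-trimethyldodeca-1,6,10-triene-4,9-diyl diacetate | C=C[C@H](C)[C@H](OC(C)=O)C/C=C(/C)C[C@H](C=C(C)C)OC(C)=O | intermediate
16 | 9-[(3S,4R,6Z,9R)-4,9-diacetoxy-3,7,11-trimethyldodeca-6,10-dien-1-yl]-9-borabicyclo[3.3.1]nonane | B1(CC[C@H](C)[C@H](OC(C)=O)C/C=C(/C)C[C@H](C=C(C)C)OC(C)=O)C2CCCC1CCC2 | intermediate (not isolated)
17 | (3S,4R,6Z,9R)-1-hydroxy-3,7,11-trimethyldodeca-6,10-diene-4,9-diyl diacetate | OCC[C@H](C)[C@H](OC(C)=O)C/C=C(/C)C[C@H](C=C(C)C)OC(C)=O | intermediate
18 | (3S,4R,6Z,9R)-3,7,11-trimethyl-1-oxododeca-6,10-diene-4,9-diyl diacetate | O=CC[C@H](C)[C@H](OC(C)=O)C/C=C(/C)C[C@H](C=C(C)C)OC(C)=O | intermediate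
19 | (1S,2R,4S,5R,9R)-5,9-diacetoxybisabola-7(14),10-dien-2-ol (trans-2-hydroxycyclohexane with a 1-methylene-substituted side chain at C1) | O[C@@H]1C[C@H](C)[C@H](OC(C)=O)C[C@H]1C(=C)C[C@H](C=C(C)C)OC(C)=O | intermediate
20 | (1S,2R,4S,5R,7R,9R)-5,9-diacetoxybisabol-10-en-2-ol | O[C@@H]1C[C@H](C)[C@H](OC(C)=O)C[C@H]1[C@H](C)C[C@H](C=C(C)C)OC(C)=O | intermediate
21 | angelic acid, (Z)-2-methylbut-2-enoic acid | C/C=C(/C)C(=O)O | starting material
22 | (1S,2R,4S,5R,7R,9R)-5,9-diacetoxy-2-(angeloyloxy)bisabol-10-ene, CNP0286954.1 | C/C=C(/C)C(=O)O[C@@H]1C[C@H](C)[C@H](OC(C)=O)C[C@H]1[C@H](C)C[C@H](C=C(C)C)OC(C)=O | target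

Total steps: 11. Longest linear sequence: 11 steps (from 1).

Steps most likely to fail

Step 9 (ene cyclisation). The Lewis acid may ionise or transpose the C9 allylic acetate instead of activating only the aldehyde, and the preference for the chair with equatorial C4 methyl and axial C5 acetoxy may be eroded, giving the C1/C2 diastereomer. The fallback carries O9 as its silyl ether through the cyclisation; it sets out from 13 and comes back at 22. Only the free C5 hydroxyl of 13 is acetylated (Ac2O, pyridine, DMAP) to give (3S,4R,6Z,9R)-9-(tert-butyldimethylsilyloxy)-3,7,11-trimethyldodeca-1,6,10-trien-4-yl acetate F1. Hydroboration–oxidation as in step 7 should give (3S,4R,6Z,9R)-9-(tert-butyldimethylsilyloxy)-1-hydroxy-3,7,11-trimethyldodeca-6,10-dien-4-yl acetate F2, and Dess–Martin oxidation (3S,4R,6Z,9R)-9-(tert-butyldimethylsilyloxy)-3,7,11-trimethyl-1-oxododeca-6,10-dien-4-yl acetate F3. The ene cyclisation is then run with ZnBr2 (1.2 equiv, toluene, 0 °C), which an allylic silyl ether should tolerate, to give (1S,2R,4S,5R,9R)-5-acetoxy-9-(tert-butyldimethylsilyloxy)bisabola-7(14),10-dien-2-ol F4. Directed hydrogenation as in step 10 should give (1S,2R,4S,5R,7R,9R)-5-acetoxy-9-(tert-butyldimethylsilyloxy)bisabol-10-en-2-ol F5, and Yamaguchi angeloylation as in step 11 (1S,2R,4S,5R,7R,9R)-5-acetoxy-2-(angeloyloxy)-9-(tert-butyldimethylsilyloxy)bisabol-10-ene F6. HF·pyridine in THF then frees (1S,2R,4S,5R,7R,9R)-5-acetoxy-2-(angeloyloxy)bisabol-10-en-9-ol F7, and Ac2O/pyridine/DMAP gives 22.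

Step 10 (directed hydrogenation). Hydrogen may be delivered through the other C1–C7 rotamer of the rhodium chelate (C7 epimer), the 1,1-disubstituted alkene may isomerise into the ring-adjacent tetrasubstituted position before it is reduced, or C10=C11 may be reduced through binding of the metal to the C9 acetate. The fallback replaces substrate control by catalyst control; it sets out from 19 and comes back at 20. Alcohol 19 is hydrogenated with a chiral ruthenium diacetate–BINAP complex, Ru(OAc)2[(S)-BINAP] or its (R) antipode, whichever is matched with the substrate, in MeOH under H2. Catalysts of this kind reduce allylic and homoallylic alcohols under combined hydroxyl binding and ligand control and leave isolated trisubstituted alkenes alone. This fallback makes no new compound (F0).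

Step 4 (iron-catalysed carbomagnesiation). Methyl may be delivered to the wrong alkyne carbon, or the syn course may be lost, so that regioisomers or the E alkene form. The fallback builds the Z alkene by zirconium-catalysed methylalumination with chelation-driven isomerisation (Negishi carboalumination in its anti mode for homopropargylic alcohols); it sets out from 4 and comes back at 10. Alcohol 4 is treated with AlMe3 and Cp2ZrCl2 in 1,2-dichloroethane, heated so that the syn adduct isomerises to the chelated alkoxyalane, and quenched with I2 to give (1Z,4R)-1-iodo-2,6-dimethylhepta-1,5-dien-4-ol F8. TBSCl/imidazole gives tert-butyl{[(1Z,4R)-1-iodo-2,6-dimethylhepta-1,5-dien-4-yl]oxy}dimethylsilane F9. Iodine–lithium exchange (t-BuLi, Et2O, −78 °C) and opening of oxirane 6 with BF3·OEt2 should then give 10 with retention of the alkene geometry.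

Further compounds
F1 | step 9 | (3S,4R,6Z,9R)-9-(tert-butyldimethylsilyloxy)-3,7,11-trimethyldodeca-1,6,10-trien-4-yl acetate | C=C[C@H](C)[C@H](OC(C)=O)C/C=C(/C)C[C@H](C=C(C)C)O[Si](C)(C)C(C)(C)C
F2 | step 9 | (3S,4R,6Z,9R)-9-(tert-butyldimethylsilyloxy)-1-hydroxy-3,7,11-trimethyldodeca-6,10-dien-4-yl acetate | OCC[C@H](C)[C@H](OC(C)=O)C/C=C(/C)C[C@H](C=C(C)C)O[Si](C)(C)C(C)(C)C
F3 | step 9 | (3S,4R,6Z,9R)-9-(tert-butyldimethylsilyloxy)-3,7,11-trimethyl-1-oxododeca-6,10-dien-4-yl acetate | O=CC[C@H](C)[C@H](OC(C)=O)C/C=C(/C)C[C@H](C=C(C)C)O[Si](C)(C)C(C)(C)C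
F4 | step 9 | (1S,2R,4S,5R,9R)-5-acetoxy-9-(tert-butyldimethylsilyloxy)bisabola-7(14),10-dien-2-ol | O[C@@H]1C[C@H](C)[C@H](OC(C)=O)C[C@H]1C(=C)C[C@H](C=C(C)C)O[Si](C)(C)C(C)(C)C
F5 | step 9 | (1S,2R,4S,5R,7R,9R)-5-acetoxy-9-(tert-butyldimethylsilyloxy)bisabol-10-en-2-ol | O[C@@H]1C[C@H](C)[C@H](OC(C)=O)C[C@H]1[C@H](C)C[C@H](C=C(C)C)O[Si](C)(C)C(C)(C)C
F6 | step 9 | (1S,2R,4S,5R,7R,9R)-5-acetoxy-2-(angeloyloxy)-9-(tert-butyldimethylsilyloxy)bisabol-10-ene | C/C=C(/C)C(=O)O[C@@H]1C[C@H](C)[C@H](OC(C)=O)C[C@H]1[C@H](C)C[C@H](C=C(C)C)O[Si](C)(C)C(C)(C)C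
F7 | step 9 | (1S,2R,4S,5R,7R,9R)-5-acetoxy-2-(angeloyloxy)bisabol-10-en-9-ol | C/C=C(/C)C(=O)O[C@@H]1C[C@H](C)[C@H](OC(C)=O)C[C@H]1[C@H](C)C[C@H](C=C(C)C)O
F0 | step 10 | none | none
F8 | step 4 | (1Z,4R)-1-iodo-2,6-dimethylhepta-1,5-dien-4-ol | I/C=C(/C)C[C@H](C=C(C)C)O
F9 | step 4 | tert-butyl{[(1Z,4R)-1-iodo-2,6-dimethylhepta-1,5-dien-4-yl]oxy}dimethylsilane | I/C=C(/C)C[C@H](C=C(C)C)O[Si](C)(C)C(C)(C)C
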